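## Analysis of the target

Target 14 is a 2,3,4,5-tetrasubstituted tetrahydrofuran (ring atoms O1, C2, C3, C4, C5). C2 and C5 each carry a 3,4-dihydroxyphenyl group, and C3 and C4 each carry a CH2OAc arm. The SMILES puts the two aryls cis to each other, the two arms cis to each other, and each aryl trans to the arm on the neighbouring carbon. A mirror plane through O1 and the midpoint of C3–C4 makes the compound meso, (2R,3S,4R,5S), so only relative configuration has to be controlled. The aryl/arm trans relationships are the thermodynamically preferred ones, but the cis relationship between C3 and C4 is not, and it has to be set kinetically. The sensitive groups are the two catechols (oxidation to o-quinones, worst under base), the two primary acetates (cleaved or shifted by base and nucleophiles) and the benzylic C2–O1 and C5–O1 bonds, which acid ionises and hydrogenolysis can cut. The hard part is the final pattern: ordinary acylating agents do not put acetates on aliphatic hydroxyls while leaving phenols free, and a phenol deprotection after acylation would have to spare both the esters and the benzylic ring bonds. The strategy rests on the two primary hydroxyls on the CH2 groups at C3 and C4 of hexol 11 being its only aliphatic hydroxyls: a lipase accepts them and rejects the four phenolic ones, so acetylation can be the last step on an unprotected substrate.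

## Retrosynthetic reasoning

**Target 14 to hexol 11 and vinyl acetate 12.** The two acyl C–O bonds of the acetates are cut. Cutting here, and not at a phenol protecting group, means that nothing has to be removed once the esters exist. The forward reaction must acetylate both aliphatic hydroxyls (through monoacetate 13) and none of the four phenolic ones.

**Hexol 11 to tetrabenzyl diol 10.** The four phenolic O–CH2 bonds are cut. Benzyl ethers survive base, hydride and the photolysis used earlier, and they come off under neutral conditions. The forward hydrogenolysis has to stop before the ring bonds C2–O1 and C5–O1 are attacked.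

**Diol 10 to diester 9.** Only the oxidation level of the two arms changes. The ester groups are needed earlier because they activate the two-carbon partner in the ring-forming step. The forward reduction must not epimerise C3 or C4.

**Diester 9 to epoxide 6 and dimethyl maleate 7.** The symmetry-related bonds C2–C3 and C4–C5 are cut, which leads back through carbonyl ylide 8. This splits the meso ring into a symmetric C2–O1–C5 unit carrying both aryls and a symmetric Z-configured C3–C4 unit carrying both arms. The ring and all four stereocentres then arise in one step. A cut at a C–O bond would instead require an open-chain 1,4-diol with four stereocentres already in place. The forward reaction has to open 6 to 8, let 8 react in its extended shape (aryls cis), add suprafacially to 7 (arms cis), and approach with the esters turned away from the aryls (aryl trans to arm).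

**Epoxide 6 to aldehyde 1 and sulfonium salt 4.** The oxirane C–C bond and one C–O bond are cut, which leads back through ylide 5. Both halves come from the same aldehyde, and no peracid touches the acid-sensitive, electron-rich epoxide. The geometry of 6 is not critical, because opening to 8 erases it.

**Salt 4 to bromide 3, alcohol 2 and aldehyde 1.** The C–S bond, the C–Br bond and a C–H bond are cut in turn. These are standard functional-group changes on a benzylic carbon.

## Alternatives that were turned down

**Alternative 1:** The C2–C3 bond is disconnected, closing the tetrahydrofuran onto a preformed lactone. In the forward step Rh2(OAc)4 decomposes the α-diazo lactone A2, and the carbene at the future C3 inserts into the benzylic C–H bond of the arylmethyl ether to give the cis-fused lactone A1.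
- **For:** The insertion is intramolecular and five-membered. The ring fusion forces the C3/C4 arms cis and should put the aryls on the convex face. On relative stereocontrol this is more predictable than an intermolecular cycloaddition.
- **Against:** The carbene has a hydrogen on the adjacent C4, so hydride migration with alkene formation competes. The electron-rich arenes invite aromatic addition. A2 needs two stereocentres set in a linear sequence and a diazo transfer onto a lactone.
- **Comparison:** The route builds a meso molecule unsymmetrically and is clearly longer. After A1 it still needs reduction, debenzylation and the same chemoselective acetylation. The chosen strategy is shorter and uses the symmetry, and its one stereochemical weak point can be corrected by equilibration at the benzylic carbons.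

**Alternative 2:** Both C2–aryl and C5–aryl bonds are disconnected. In the forward step Ir[dF(CF3)ppy]2(dtbbpy)PF6 and NiCl2·glyme with 4,4′-di-tert-butyl-2,2′-bipyridine under blue light decarboxylate diacid A4 twice and couple the α-oxy radicals with aryl bromide A5 to give A3.
- **For:** The cis arms come from a rigid bicyclic template. The acetates are installed before the aryls, so no chemoselective acylation is needed at all. On that point it is stronger than the chosen route.
- **Against:** Two couplings must succeed on one molecule. A5 is electron-rich and slow in oxidative addition to low-valent nickel, so protodecarboxylation competes. The configuration at C2 and C5 depends on modest induction from the neighbouring arm. The last step is still a hydrogenolysis beside the benzylic ring bonds.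
- **Comparison:** The risk sits in a twofold step without close precedent. The chosen strategy answers the acylation problem with a mild, well-precedented enzymatic step.

**Alternative 3:** O1–C2 and C3–C4 are disconnected. In the forward step zerovalent palladium (Pd2(dba)3 with a phosphine) opens vinyl epoxide A7 to a π-allyl alkoxide. Its oxygen adds to benzylidene malonate A8 and the malonate carbon closes on the allyl unit to give A6.
- **For:** The step is convergent and catalytic, and both partners are close to aldehyde 1. In convergence it equals the chosen route.
- **Against:** A6 has a geminal diester at C3 and a vinyl group at C4. Decarboxylation must then set C3 by protonation, and the required arm is cis to its C4 neighbour, which is not the favoured outcome. Ozonolysis beside electron-rich arenes and two reductions follow. The oxa-Michael step is reversible, and the electron-rich acceptor A8 is weak.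
- **Comparison:** It needs at least five more steps before hexol 11 and leaves C3 poorly controlled. The chosen strategy fixes the C3/C4 cis relationship by stereospecific addition to a Z-alkene.

Key step: step 8

Remark: the target is meso, so chiral intermediates are used as racemates and no absolute stereocontrol is required.

## Route

Step 1
Reactants: 1 3,4-bis(benzyloxy)benzaldehyde
Product: 2 [3,4-bis(benzyloxy)phenyl]methanol
Conditions: NaBH4, MeOH/THF, 0 °C to rt
Reagents that add atoms: none
Why: Borohydride reduction of an aromatic aldehyde; the benzyl ethers are inert and no stereocentre is formed.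

Step 2
Reactants: 2 [3,4-bis(benzyloxy)phenyl]methanol
Product: 3 4-(bromomethyl)-1,2-bis(benzyloxy)benzene
Conditions: PBr3 (0.4 equiv), CH2Cl2, 0 °C
Reagents that add atoms: phosphorus tribromide, BrP(Br)Br
Why: Bromination of a benzylic alcohol through its phosphite ester is fast for this electron-rich system at 0 °C; the labile bromide is washed with aqueous NaHCO3 and used at once.

Step 3
Reactants: 3 4-(bromomethyl)-1,2-bis(benzyloxy)benzene
Product: 4 1-[3,4-bis(benzyloxy)benzyl]tetrahydrothiophen-1-ium bromide
Conditions: tetrahydrothiophene (1.5 equiv), acetone, rt
Reagents that add atoms: tetrahydrothiophene, C1CCSC1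
Why: SN2 S-alkylation of the sulfide by the reactive benzylic bromide; the salt should precipitate from acetone and is collected by filtration.

Step 4
Reactants: 4 1-[3,4-bis(benzyloxy)benzyl]tetrahydrothiophen-1-ium bromide; 1 3,4-bis(benzyloxy)benzaldehyde
Product: 6 trans-2,3-bis[3,4-bis(benzyloxy)phenyl]oxirane (racemic), via sulfonium benzylide 5 (not isolated)
Conditions: KOH (powdered), MeCN/H2O 9:1, rt
Reagents that add atoms: none
Why: Corey–Chaykovsky epoxidation: KOH deprotonates 4 to the semi-stabilised ylide 5, which adds to aldehyde 1 and closes the oxirane with loss of the sulfide. Reversible addition favours the trans epoxide, and the geometry is erased anyway in step 5. No peracid is used, and the acid-sensitive epoxide is purified by crystallisation or on base-washed silica.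

Step 5
Reactants: 6 trans-2,3-bis[3,4-bis(benzyloxy)phenyl]oxirane; 7 dimethyl maleate
Product: 9 dimethyl (2R,3R,4S,5S)-2,5-bis[3,4-bis(benzyloxy)phenyl]tetrahydrofuran-3,4-dicarboxylate (meso; aryls cis; esters cis; each aryl trans to the adjacent ester), via carbonyl ylide 8 (not isolated)
Conditions: hν (>300 nm, Pyrex), 1,4-dicyanonaphthalene (0.2 equiv), 7 (5 equiv), MeCN/CH2Cl2, degassed, rt
Reagents that add atoms: none
Why: Known electron-transfer-sensitised opening of 2,3-diaryloxiranes followed by 1,3-dipolar cycloaddition: the excited sensitiser oxidises 6, the oxirane C–C bond cleaves, and back electron transfer gives ylide 8, which adds in a concerted way to the electron-poor alkene 7. The relaxed extended ylide has both aryls outward and so gives the 2,5-cis relationship, and suprafacial addition carries the Z geometry of 7 into the 3,4-cis esters. The exo approach, with the esters away from the aryl-bearing flank, should be preferred on steric grounds and sets each ester trans to its neighbouring aryl; the all-cis endo adduct is the expected by-product and is removed by chromatography.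

Step 6
Reactants: 9 dimethyl (2R,3R,4S,5S)-2,5-bis[3,4-bis(benzyloxy)phenyl]tetrahydrofuran-3,4-dicarboxylate
Product: 10 [(2R,3S,4R,5S)-2,5-bis[3,4-bis(benzyloxy)phenyl]tetrahydrofuran-3,4-diyl]dimethanol (meso)
Conditions: LiAlH4, THF, 0 °C to rt; aq NaOH work-up
Reagents that add atoms: none
Why: Hydride reduction of both esters to primary alcohols; with the ester added to excess hydride at 0 °C, reduction should outrun enolisation, so the cis relationship at C3/C4 is kept. Benzyl ethers and the ring ether are inert.

Step 7
Reactants: 10 [(2R,3S,4R,5S)-2,5-bis[3,4-bis(benzyloxy)phenyl]tetrahydrofuran-3,4-diyl]dimethanol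
Product: 11 4,4′-[(2R,3S,4R,5S)-3,4-bis(hydroxymethyl)tetrahydrofuran-2,5-diyl]dibenzene-1,2-diol (meso hexol)
Conditions: H2 (1 atm), Pd/C (10 wt%), EtOAc/MeOH, rt
Reagents that add atoms: none
Why: Catalytic hydrogenolysis of aryl benzyl ethers, which cleave much faster than the dialkyl-type benzylic bonds C2–O1 and C5–O1 under neutral conditions at 1 atm. The reaction is stopped at complete debenzylation, the catalyst is filtered under argon, and the air-sensitive hexol is used directly; no stereocentre is touched.

Step 8
Reactants: 11 4,4′-[(2R,3S,4R,5S)-3,4-bis(hydroxymethyl)tetrahydrofuran-2,5-diyl]dibenzene-1,2-diol; 12 vinyl acetate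
Product: 14 [(2R,3S,4R,5S)-2,5-bis(3,4-dihydroxyphenyl)tetrahydrofuran-3,4-diyl]bis(methylene) diacetate (meso; the target CNP0416169.1), via monoacetate 13 (not isolated)
Conditions: immobilised Candida antarctica lipase B, 12 (excess), THF, 40 °C, Ar
Reagents that add atoms: none
Why: Serine-hydrolase transesterification: the active-site serine attacks 12 to give an acetyl-enzyme and vinyl alcohol, which tautomerises to acetaldehyde and makes the transfer irreversible. A primary hydroxyl of 11 bound in the alcohol pocket then attacks the acetyl-enzyme to give monoacetate 13, which passes through the same cycle to give 14. The closest known reaction type is lipase-catalysed acetylation with vinyl acetate of primary aliphatic hydroxyls in polyphenolic alcohols, which leaves the phenols free. No ring closes and no stereocentre is formed; 13 is chiral only because one of two enantiotopic arms has reacted, and either enantiomer converges on meso 14. The step needs acylation of the two aliphatic hydroxyls and of none of the four phenolic ones, and it needs both arms to react. Phenols are poor acceptors for the acetyl-enzyme, and any aryl acetate formed is an activated ester that the enzyme would cleave again by alcoholysis. The CH2OH groups lie trans to the neighbouring aryls and are exposed, and excess irreversible donor drives the second acylation. Neutral conditions under argon spare the catechols and the benzylic ring bonds, and the enzyme is removed by filtration before chromatography.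

## Compound list

1 | 3,4-bis(benzyloxy)benzaldehyde | O=Cc1ccc(OCc2ccccc2)c(OCc2ccccc2)c1 | starting material
2 | [3,4-bis(benzyloxy)phenyl]methanol | OCc1ccc(OCc2ccccc2)c(OCc2ccccc2)c1 | intermediate
3 | 4-(bromomethyl)-1,2-bis(benzyloxy)benzene | BrCc1ccc(OCc2ccccc2)c(OCc2ccccc2)c1 | intermediate
4 | 1-[3,4-bis(benzyloxy)benzyl]tetrahydrothiophen-1-ium bromide | [Br-].C(c1ccc(OCc2ccccc2)c(OCc2ccccc2)c1)[S+]1CCCC1 | intermediate
5 | sulfonium benzylide from 4 (not isolated) | [CH-](c1ccc(OCc2ccccc2)c(OCc2ccccc2)c1)[S+]1CCCC1 | intermediate
6 | trans-2,3-bis[3,4-bis(benzyloxy)phenyl]oxirane (racemic) | c1ccccc1COc1ccc(cc1OCc1ccccc1)[C@@H]1[C@H](O1)c1ccc(OCc2ccccc2)c(OCc2ccccc2)c1 | intermediate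
7 | dimethyl maleate | COC(=O)/C=C\C(=O)OC | starting material
8 | extended (aryls outward) 1,3-bis[3,4-bis(benzyloxy)phenyl] carbonyl ylide (not isolated) | [CH-](c1ccc(OCc2ccccc2)c(OCc2ccccc2)c1)/[O+]=C/c1ccc(OCc2ccccc2)c(OCc2ccccc2)c1 | intermediate
9 | dimethyl (2R,3R,4S,5S)-2,5-bis[3,4-bis(benzyloxy)phenyl]tetrahydrofuran-3,4-dicarboxylate (meso) | COC(=O)[C@@H]1[C@H](C(=O)OC)[C@@H](c2ccc(OCc3ccccc3)c(OCc3ccccc3)c2)O[C@H]1c1ccc(OCc2ccccc2)c(OCc2ccccc2)c1 | intermediate
10 | [(2R,3S,4R,5S)-2,5-bis[3,4-bis(benzyloxy)phenyl]tetrahydrofuran-3,4-diyl]dimethanol (meso) | OC[C@@H]1[C@H](CO)[C@@H](c2ccc(OCc3ccccc3)c(OCc3ccccc3)c2)O[C@H]1c1ccc(OCc2ccccc2)c(OCc2ccccc2)c1 | intermediate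
11 | 4,4′-[(2R,3S,4R,5S)-3,4-bis(hydroxymethyl)tetrahydrofuran-2,5-diyl]dibenzene-1,2-diol (meso hexol) | OC[C@@H]1[C@H](CO)[C@@H](c2ccc(O)c(O)c2)O[C@H]1c1ccc(O)c(O)c1 | intermediate
12 | vinyl acetate | C=COC(C)=O | starting material
13 | monoacetate of hexol 11 (one arm acetylated; either enantiomer; not isolated) | CC(=O)OC[C@@H]1[C@H](CO)[C@@H](c2ccc(O)c(O)c2)O[C@H]1c1ccc(O)c(O)c1 | intermediate
14 | [(2R,3S,4R,5S)-2,5-bis(3,4-dihydroxyphenyl)tetrahydrofuran-3,4-diyl]bis(methylene) diacetate (meso) | CC(=O)OC[C@@H]1[C@H](COC(C)=O)[C@@H](c2ccc(O)c(O)c2)O[C@H]1c1ccc(O)c(O)c1 | target

## Step count and least certain steps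

Total: 8 steps. Longest linear sequence: 8 steps (1 to 14); aldehyde 1 enters a second time in step 4.

**Step 5 (cycloaddition), the least certain step.** The most likely failure is poor facial selectivity. An acyclic carbonyl ylide has no strong intrinsic exo preference toward a Z-diester, so the all-cis adduct may compete or dominate. Long irradiation may also isomerise the alkene or degrade the product. The fallback sets out from epoxide 6. The photolysis is run without regard to facial selectivity, and the all-cis diester F1 (or the whole mixture of cis,cis adducts) is treated with BF3·OEt2 in CH2Cl2 at 0 °C to rt. The Lewis acid reversibly ionises C2–O1 and C5–O1 to para-alkoxybenzyl cations, the known acid-mediated epimerisation of 2-aryltetrahydrofuran lignans. C3 and C4 do not enolise under acid, so the arms stay cis. The equilibrium should favour each aryl trans to its neighbour, which is diester 9, where the route is rejoined. Control thus shifts from kinetic facial selectivity to thermodynamic equilibration; contact time is kept short to limit elimination from the cation.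

**Step 8 (key step).** The most likely failure is stalling at monoacetate 13, because the β-branched arms fit the enzyme pocket less well after the first acylation. Low solubility of 11 in enzyme-compatible solvents and catechol oxidation on long reaction times are further risks. The fallback sets out from hexol 11. Ac2O and pyridine give the hexaacetate F2. The four aryl acetates are then removed selectively with NH4OAc in aqueous MeOH at rt, a known chemoselective solvolysis that relies on phenoxide being a far better leaving group than alkoxide. This returns to 14.

**Step 7 (hydrogenolysis).** The most likely failure is over-reduction: hydrogenolytic opening of the ring at C2–O1 or C5–O1 once the para hydroxyls are free. The fallback sets out from diol 10 and is non-reductive. BCl3 with pentamethylbenzene as benzyl-cation scavenger in CH2Cl2 at −78 °C, then a MeOH quench, should give hexol 11. No new compound arises on this path (entered below as F0). If the ring bonds ionise reversibly, re-closure returns the thermodynamically preferred configuration the compound already has.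

**Step 4 (epoxide formation).** The most likely failures are ylide side reactions (sigmatropic rearrangement, hydrolysis of the salt) and acid-induced rearrangement of the electron-rich epoxide during isolation. The fallback sets out from aldehyde 1. McMurry coupling (TiCl4, Zn, THF, reflux) gives the E-stilbene F3. Epoxidation with dimethyldioxirane in acetone at 0 °C, which is neutral and acid-free, returns to epoxide 6.

## Further compounds

F1 | step 5 | dimethyl all-cis-2,5-bis[3,4-bis(benzyloxy)phenyl]tetrahydrofuran-3,4-dicarboxylate (meso; aryls cis to esters) | COC(=O)[C@@H]1[C@H](C(=O)OC)[C@H](c2ccc(OCc3ccccc3)c(OCc3ccccc3)c2)O[C@@H]1c1ccc(OCc2ccccc2)c(OCc2ccccc2)c1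
F2 | step 8 | hexaacetate of hexol 11 (meso) | CC(=O)OC[C@@H]1[C@H](COC(C)=O)[C@@H](c2ccc(OC(C)=O)c(OC(C)=O)c2)O[C@H]1c1ccc(OC(C)=O)c(OC(C)=O)c1
F0 | step 7 | none | none
F3 | step 4 | (E)-1,2-bis[3,4-bis(benzyloxy)phenyl]ethene | c1ccccc1COc1ccc(cc1OCc1ccccc1)/C=C/c1ccc(OCc2ccccc2)c(OCc2ccccc2)c1
A1 | alternative 1 | cis-fused 2,5-cis-diaryl tetrahydrofuran γ-lactone, aryls on the convex face (racemic) | O=C1OC[C@@H]2[C@@H](c3ccc(OCc4ccccc4)c(OCc4ccccc4)c3)O[C@@H](c3ccc(OCc4ccccc4)c(OCc4ccccc4)c3)[C@H]12
A2 | alternative 1 | 3-diazo-4-{[3,4-bis(benzyloxy)phenyl][3,4-bis(benzyloxy)benzyloxy]methyl}dihydrofuran-2-one (racemic) | O=C1OC[C@H]([C@@H](c2ccc(OCc3ccccc3)c(OCc3ccccc3)c2)OCc2ccc(OCc3ccccc3)c(OCc3ccccc3)c2)C1=[N+]=[N-]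
A3 | alternative 2 | tetra-O-benzyl ether of target 14 (meso) | CC(=O)OC[C@@H]1[C@H](COC(C)=O)[C@@H](c2ccc(OCc3ccccc3)c(OCc3ccccc3)c2)O[C@H]1c1ccc(OCc2ccccc2)c(OCc2ccccc2)c1
A4 | alternative 2 | 3,4-cis-bis(acetoxymethyl)tetrahydrofuran-2,5-cis-dicarboxylic acid, carboxyls trans to the arms (meso) | CC(=O)OC[C@@H]1[C@H](COC(C)=O)[C@@H](C(=O)O)O[C@H]1C(=O)O
A5 | alternative 2 | 4-bromo-1,2-bis(benzyloxy)benzene | Brc1ccc(OCc2ccccc2)c(OCc2ccccc2)c1
A6 | alternative 3 | dimethyl 2,5-cis-bis[3,4-bis(benzyloxy)phenyl]-4-vinyltetrahydrofuran-3,3-dicarboxylate, vinyl trans to the C5 aryl (racemic) | COC(=O)C1(C(=O)OC)[C@H](C=C)[C@@H](c2ccc(OCc3ccccc3)c(OCc3ccccc3)c2)O[C@H]1c1ccc(OCc2ccccc2)c(OCc2ccccc2)c1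
A7 | alternative 3 | trans-2-[3,4-bis(benzyloxy)phenyl]-3-vinyloxirane (racemic) | C=C[C@@H]1[C@H](O1)c1ccc(OCc2ccccc2)c(OCc2ccccc2)c1
A8 | alternative 3 | dimethyl 2-[3,4-bis(benzyloxy)benzylidene]malonate | COC(=O)C(=Cc1ccc(OCc2ccccc2)c(OCc2ccccc2)c1)C(=O)OC
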